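**Retrosynthetic overview**

- Feature: ring B (C5–C10, labdane numbering) is cis-fused to ring A along C5–C10 and carries C11 on C9 anti to the C10 methyl. This is the pattern of an endo [4+2] adduct of a 2-methylcyclohex-2-enone with an (E)-1-alkyl diene.
- The C8 carbinol comes from hydride opening of a 7,8-epoxide, the C1 methylene from Wolff–Kishner removal of the ketone that activated the dienophile, and the C15 acetate is put on last.
- Ring B is disconnected at C5–C6 and C9–C10 into 2,4,4-trimethylcyclohex-2-en-1-one (ring A, the 5,10-alkene) and (3S,6E)-3,7-dimethylnona-6,8-dien-1-yl acetate (C6–C9, C11–C16, the C13 centre).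
- The diene comes from (S)-citronellol (acetylation, SeO2 oxidation of the (E)-methyl, Wittig methylenation); the enone from isobutyraldehyde and ethyl vinyl ketone by enamine annulation.
- Ring order: ring A first (step 6), ring B second (step 7).

Key step: step 7

Remark on numbering: labdane numbering is used for the bicyclic compounds. Ring A is C1–C5 and C10; ring B is C5–C10; the chain C11–C15 sits on C9 with O on C15 and a methyl on C13; methyls sit on C4 (two), C8 and C10.

Remark on the protecting group: the acetate serves as C15 protection up to the cycloaddition, is knowingly lost in step 8 and is put back in step 11.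

Remark on the catalyst: the route is written for the enantiomer of the oxazaborolidine–AlBr3 Lewis acid that exposes the Si,Si face of the C5=C10 bond of 11; the first run settles the choice.

**Route**

Step 1
Reactants: 1 (S)-citronellol
Product: 2 (S)-citronellyl acetate, (3S)-3,7-dimethyloct-6-en-1-yl acetate
Conditions: Ac2O (1.2 equiv), pyridine, DMAP (cat.), CH2Cl2, 0 °C → rt
Reagents that add atoms: acetic anhydride, CC(=O)OC(C)=O
Why: Nucleophile-catalysed O-acylation of an unhindered primary alcohol, which masks the hydroxyl through the allylic oxidation, the olefination and the cycloaddition and does not touch the C13 centre.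

Step 2
Reactants: 2 (S)-citronellyl acetate
Product: 3 (3S,6E)-8-hydroxy-3,7-dimethyloct-6-en-1-yl acetate
Conditions: SeO2 (0.3 equiv), t-BuOOH (3 equiv), salicylic acid (cat.), CH2Cl2, rt
Reagents that add atoms: tert-butyl hydroperoxide, CC(C)(C)OO (terminal oxygen source); selenium dioxide, O=[Se]=O (catalytic oxygen carrier)
Why: Riley-type allylic oxidation (ene reaction, then [2,3]-sigmatropic shift) functionalises the (E)-methyl of a trisubstituted prenyl terminus selectively, as is standard for citronellyl and geranyl esters, and any enal 4 formed by over-oxidation is simply carried into step 3 together with 3.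

Step 3
Reactants: 3 (3S,6E)-8-hydroxy-3,7-dimethyloct-6-en-1-yl acetate
Product: 4 (3S,6E)-3,7-dimethyl-8-oxooct-6-en-1-yl acetate
Conditions: Dess–Martin periodinane (1.2 equiv), CH2Cl2, 0 °C → rt
Reagents that add atoms: none
Why: Dess–Martin oxidation of a primary allylic alcohol stops at the enal under near-neutral conditions that preserve the (E)-geometry and the acetate.

Step 4
Reactants: 4 (3S,6E)-3,7-dimethyl-8-oxooct-6-en-1-yl acetate
Product: 5 (3S,6E)-3,7-dimethylnona-6,8-dien-1-yl acetate
Conditions: Ph3PCH3Br (1.2 equiv), KN(SiMe3)2 (1.1 equiv), THF, 0 °C; then 4, −78 → 0 °C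
Reagents that add atoms: methyltriphenylphosphonium bromide, C[P+](c1ccccc1)(c1ccccc1)c1ccccc1.[Br-]
Why: Wittig methylenation, in which the non-stabilised ylide adds to the aldehyde far faster than to the acetate at low temperature, the base is kept below the amount of phosphonium salt so that none is left to cleave the ester, and the trisubstituted (E)-alkene is not touched.

Step 5
Reactants: 6 isobutyraldehyde
Product: 7 1-(2-methylprop-1-en-1-yl)pyrrolidine
Conditions: pyrrolidine (1.1 equiv), toluene, reflux, Dean–Stark; distillation
Reagents that add atoms: pyrrolidine, C1CCNC1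
Why: Condensation of an α-branched aldehyde with a secondary amine under azeotropic removal of water gives the enamine needed for a Stork-type annulation.

Step 6
Reactants: 7 1-(2-methylprop-1-en-1-yl)pyrrolidine; 8 ethyl vinyl ketone
Product: 11 2,4,4-trimethylcyclohex-2-en-1-one, via dihydropyran adduct 9 (not isolated), via keto aldehyde 10 (not isolated)
Conditions: neat, 0 °C → rt; then 6 M aq. HCl, rt → 60 °C
Reagents that add atoms: none
Why: Stork enamine conjugate addition to the vinyl ketone, acid hydrolysis and intramolecular aldol condensation (a Robinson-type annulation) close ring A, the α-carbon of the ethyl ketone condensing with the aldehyde so that the ring carries the 2-methyl and the 4,4-dimethyl groups.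

Step 7
Reactants: 5 (3S,6E)-3,7-dimethylnona-6,8-dien-1-yl acetate; 11 2,4,4-trimethylcyclohex-2-en-1-one
Product: 12 (3S)-3-methyl-5-[(1S,4aS,8aR)-2,5,5,8a-tetramethyl-8-oxo-1,4,4a,5,6,7,8,8a-octahydronaphthalen-1-yl]pentyl acetate (cis-fused 1-oxo-7-ene; H5 and the 10-methyl syn, C11 anti to the 10-methyl)
Conditions: 11 (2.5 equiv), AlBr3 adduct of 3,3-diphenyl-1-(2-methylphenyl)tetrahydro-1H,3H-pyrrolo[1,2-c][1,3,2]oxazaborole (20 mol%, using the enantiomer that gives 12), CH2Cl2, −40 → 0 °C
Reagents that add atoms: none
Why: Proposed new method: the chiral Lewis acid binds the C1 carbonyl of 11, lowers the enone LUMO and lets the diene add in one concerted, asynchronous [4+2] step in which the C5–C6 bond runs ahead of the C9–C10 bond; the closest known reactions are the Lewis-acid-promoted Diels–Alder additions of acyclic dienes to 2-methylcyclohex-2-enones and the enantioselective oxazaborolidine–AlBr3-catalysed additions to cyclohex-2-enones, whereas an α-methyl, γ,γ-dimethyl enone has not been shown to react under catalyst control. Ring B is closed by this intermolecular cycloaddition, each partner reacting suprafacially, so both ring-B bonds are made in the one event. C5 and C10 are set together by addition to a single face of the ring alkene, which makes the fusion cis (H5 and the 10-methyl syn), and C9 is set by the endo placement of the complexed C1 carbonyl under the diene combined with the (E)-geometry at C8=C9, which puts C11 syn to C1 and anti to the 10-methyl. The step needs regio-, endo- and facial selectivity: the alkyl group on C9 gives the unsubstituted terminus C6 the larger HOMO coefficient, and the neopentyl-like β-carbon C5 can accept only that CH2 terminus in the leading bond, so the 1-substituent should outweigh the opposing 8-methyl, while the Lewis-acid-bound carbonyl secures endo. The absolute sense is not set by the substrate, whose C13 centre is too remote, but by the catalyst, which must expose the Si,Si face of the C5=C10 bond.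

Step 8
Reactants: 12 cis-fused 1-oxo-7-ene acetate
Product: 14 (3S)-3-methyl-5-[(1S,4aS,8aR)-2,5,5,8a-tetramethyl-1,4,4a,5,6,7,8,8a-octahydronaphthalen-1-yl]pentan-1-ol, via hydrazone 13 (not isolated)
Conditions: N2H4·H2O (10 equiv), KOH (6 equiv), diethylene glycol, 130 °C; then water distilled off, 200–210 °C
Reagents that add atoms: none
Why: Wolff–Kishner reduction in the Huang-Minlon form converts the C1 carbonyl into a methylene through loss of N2 from the hydrazone anion, the neighbouring C10 is quaternary so no stereocentre can epimerise, the isolated trisubstituted alkene is inert to the base, and the concurrent saponification of the acetate is accepted because the ester is restored in step 11.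

Step 9
Reactants: 14 cis-fused 7-en-15-ol
Product: 15 (3S)-3-methyl-5-[(5S,7R,8S,9R,10R)-7,8-epoxy-4,4,8,10-tetramethyldecalin-9-yl]pentan-1-ol (labdane numbering; oxirane on the ring-B face that carries H5, H9 and the 10-methyl, anti to C11)
Conditions: mCPBA (1.2 equiv), NaHCO3, CH2Cl2, 0 °C
Reagents that add atoms: 3-chloroperoxybenzoic acid, OOC(=O)c1cccc(Cl)c1
Why: Prilezhaev epoxidation of the only alkene should deliver oxygen to the convex face of the cis-fused bicycle, anti to the C11 chain on the allylic C9 and away from ring A, which folds over the other face, and this sets C7 and C8.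

Step 10
Reactants: 15 7,8-epoxide
Product: 16 (1R,2R,4aS,8aR)-1-[(3S)-5-hydroxy-3-methylpentyl]-2,5,5,8a-tetramethyldecahydronaphthalen-2-ol
Conditions: LiAlH4 (3 equiv), THF, reflux; aq. NaOH work-up
Reagents that add atoms: none
Why: LiAlH4 reduction of a trisubstituted epoxide proceeds by SN2 attack of hydride at the less substituted C7, which leaves the C8–O bond intact so that the tertiary hydroxyl keeps the configuration set in step 9.

Step 11
Reactants: 16 8,15-diol
Product: 17 (3S)-5-[(1R,2R,4aS,8aR)-2-hydroxy-2,5,5,8a-tetramethyldecahydronaphthalen-1-yl]-3-methylpentyl acetate (target)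
Conditions: Ac2O (1.5 equiv), pyridine, CH2Cl2, 0 °C → rt
Reagents that add atoms: acetic anhydride, CC(=O)OC(C)=O
Why: Selective O-acylation, in which the primary C15 hydroxyl is acetylated under conditions (no DMAP, ambient temperature) that leave the hindered tertiary C8 hydroxyl unchanged.

**Compound list**

1 | (S)-citronellol, (3S)-3,7-dimethyloct-6-en-1-ol | OCC[C@@H](C)CCC=C(C)C | starting material
2 | (S)-citronellyl acetate | CC(=O)OCC[C@@H](C)CCC=C(C)C | intermediate
3 | (3S,6E)-8-hydroxy-3,7-dimethyloct-6-en-1-yl acetate | CC(=O)OCC[C@@H](C)CC/C=C(\C)CO | intermediate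
4 | (3S,6E)-3,7-dimethyl-8-oxooct-6-en-1-yl acetate | CC(=O)OCC[C@@H](C)CC/C=C(\C)C=O | intermediate
5 | (3S,6E)-3,7-dimethylnona-6,8-dien-1-yl acetate | CC(=O)OCC[C@@H](C)CC/C=C(C)/C=C | intermediate
6 | isobutyraldehyde | CC(C)C=O | starting material
7 | 1-(2-methylprop-1-en-1-yl)pyrrolidine | CC(C)=CN1CCCC1 | intermediate
8 | ethyl vinyl ketone, pent-1-en-3-one | CCC(=O)C=C | starting material
9 | 6-ethyl-3,3-dimethyl-2-(pyrrolidin-1-yl)-3,4-dihydro-2H-pyran (racemic) | CCC1=CCC(C)(C)C(N2CCCC2)O1 | intermediate
10 | 2,2-dimethyl-5-oxoheptanal | CCC(=O)CCC(C)(C)C=O | intermediate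
11 | 2,4,4-trimethylcyclohex-2-en-1-one | CC1=CC(C)(C)CCC1=O | intermediate
12 | (3S)-3-methyl-5-[(1S,4aS,8aR)-2,5,5,8a-tetramethyl-8-oxo-1,4,4a,5,6,7,8,8a-octahydronaphthalen-1-yl]pentyl acetate | CC(=O)OCC[C@@H](C)CC[C@@H]1[C@]2(C)C(=O)CCC(C)(C)[C@@H]2CC=C1C | intermediate
13 | (3S)-5-[(1S,4aS,8aR)-8-hydrazinylidene-2,5,5,8a-tetramethyl-1,4,4a,5,6,7,8,8a-octahydronaphthalen-1-yl]-3-methylpentan-1-ol | OCC[C@@H](C)CC[C@@H]1[C@]2(C)C(=NN)CCC(C)(C)[C@@H]2CC=C1C | intermediate
14 | (3S)-3-methyl-5-[(1S,4aS,8aR)-2,5,5,8a-tetramethyl-1,4,4a,5,6,7,8,8a-octahydronaphthalen-1-yl]pentan-1-ol | OCC[C@@H](C)CC[C@@H]1[C@]2(C)CCCC(C)(C)[C@@H]2CC=C1C | intermediate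
15 | (3S)-3-methyl-5-[(5S,7R,8S,9R,10R)-7,8-epoxy-4,4,8,10-tetramethyldecalin-9-yl]pentan-1-ol (labdane numbering) | OCC[C@@H](C)CC[C@@H]1[C@]2(C)CCCC(C)(C)[C@@H]2C[C@H]3O[C@]31C | intermediate
16 | (1R,2R,4aS,8aR)-1-[(3S)-5-hydroxy-3-methylpentyl]-2,5,5,8a-tetramethyldecahydronaphthalen-2-ol | OCC[C@@H](C)CC[C@@H]1[C@]2(C)CCCC(C)(C)[C@@H]2CC[C@@]1(C)O | intermediate
17 | (3S)-5-[(1R,2R,4aS,8aR)-2-hydroxy-2,5,5,8a-tetramethyldecahydronaphthalen-1-yl]-3-methylpentyl acetate | CC(=O)OCC[C@@H](C)CC[C@@H]1[C@]2(C)CCCC(C)(C)[C@@H]2CC[C@@]1(C)O | target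

**Step count**

Total: 11 steps. Longest linear sequence: 9 steps (steps 1–4 and 7–11, from (S)-citronellol); the enone branch (steps 5 and 6) joins at step 7.

**Steps most likely to fail**

1. Step 7 (Proposed new method).
   - What may go wrong: the cycloaddition of the hindered, trisubstituted enone may be slow under a catalytic Lewis acid, so that diene oligomerisation or catalyst inhibition by the acetate takes over. Facial discrimination may also be weak, because the enone has no α-hydrogen to organise its binding to the catalyst, so that both decalin antipodes form on the (13S)-chain.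
   - Fallback: it sets out from 5 and 11 and comes back at 12. The two partners are combined under a stoichiometric achiral Lewis acid (EtAlCl2, 1.5 equiv, toluene, 0 → 40 °C), the established way of adding acyclic dienes to 2-methylcyclohex-2-enones. Without catalyst control this should give 12 together with its diastereomer of antipodal decalin configuration, (3S)-3-methyl-5-[(1R,4aR,8aS)-2,5,5,8a-tetramethyl-8-oxo-1,4,4a,5,6,7,8,8a-octahydronaphthalen-1-yl]pentyl acetate F1. The two differ only in the sense of the bicycle relative to the remote C13 centre, so they are treated as a quasi-enantiomeric pair and separated by preparative chromatography on a chiral stationary phase (cellulose tris(3,5-dimethylphenylcarbamate)); 12 then enters step 8.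

2. Step 8.
   - What may go wrong: hydrazone formation at the C1 carbonyl, which is flanked by the quaternary C10, may be incomplete, azine formation may compete, or the 7,8-alkene may migrate in hot alkali.
   - Fallback: it sets out from 12 and comes back at 14, replacing the ionic deoxygenation by a radical one. NaBH4 (MeOH–THF, 0 °C → rt) should reduce the ketone to the C1 carbinol, (3S)-5-[(1S,4aS,8aR)-8-hydroxy-2,5,5,8a-tetramethyl-1,4,4a,5,6,7,8,8a-octahydronaphthalen-1-yl]-3-methylpentyl acetate F2 (configuration at the carbinol carbon immaterial). 1,1'-Thiocarbonyldiimidazole with DMAP in refluxing toluene should convert it into the O-alkyl imidazole-1-carbothioate F3. Barton–McCombie reduction (Bu3SnH, AIBN, toluene, reflux) should give the deoxygenated acetate, (3S)-3-methyl-5-[(1S,4aS,8aR)-2,5,5,8a-tetramethyl-1,4,4a,5,6,7,8,8a-octahydronaphthalen-1-yl]pentyl acetate F4. Methanolysis (K2CO3, MeOH, rt) then gives 14.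

3. Step 9.
   - What may go wrong: poor facial discrimination, or attack of the peracid on the concave face if the 10-methyl, axial in one ring-B conformer, shields the convex face at C8; either would place the C8 oxygen syn to C11.
   - Fallback: it sets out from 14 and comes back at 16, replacing syn delivery of oxygen by an anti addition. Oxymercuration (Hg(OAc)2, THF–H2O, rt) should give the trans-hydroxy organomercurial, the 7-(acetoxymercurio)-8-hydroxy compound F5. Here the electrophile takes the face the peracid prefers and water enters C8 from the opposite face under trans-diaxial control. Reduction in the same flask (NaBH4, aq. NaOH) removes the mercury and gives 16, which is purified from any C8 epimer by chromatography.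

**Further compounds**

F1 | step 7 | (3S)-3-methyl-5-[(1R,4aR,8aS)-2,5,5,8a-tetramethyl-8-oxo-1,4,4a,5,6,7,8,8a-octahydronaphthalen-1-yl]pentyl acetate | CC(=O)OCC[C@@H](C)CC[C@H]1[C@@]2(C)C(=O)CCC(C)(C)[C@H]2CC=C1C
F2 | step 8 | (3S)-5-[(1S,4aS,8aR)-8-hydroxy-2,5,5,8a-tetramethyl-1,4,4a,5,6,7,8,8a-octahydronaphthalen-1-yl]-3-methylpentyl acetate | CC(=O)OCC[C@@H](C)CC[C@@H]1[C@]2(C)C(O)CCC(C)(C)[C@@H]2CC=C1C
F3 | step 8 | O-[(4aS,8S,8aR)-8-[(3S)-5-acetoxy-3-methylpentyl]-4,4,7,8a-tetramethyl-1,2,3,4,4a,5,8,8a-octahydronaphthalen-1-yl] 1H-imidazole-1-carbothioate | CC(=O)OCC[C@@H](C)CC[C@@H]1[C@]2(C)C(OC(=S)n3ccnc3)CCC(C)(C)[C@@H]2CC=C1C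
F4 | step 8 | (3S)-3-methyl-5-[(1S,4aS,8aR)-2,5,5,8a-tetramethyl-1,4,4a,5,6,7,8,8a-octahydronaphthalen-1-yl]pentyl acetate | CC(=O)OCC[C@@H](C)CC[C@@H]1[C@]2(C)CCCC(C)(C)[C@@H]2CC=C1C
F5 | step 9 | (1R,2S,4aS,8aR)-3-(acetoxymercurio)-1-[(3S)-5-hydroxy-3-methylpentyl]-2,5,5,8a-tetramethyldecahydronaphthalen-2-ol (mercury trans to the hydroxyl) | OCC[C@@H](C)CC[C@@H]1[C@]2(C)CCCC(C)(C)[C@@H]2C[C@H]([Hg]OC(C)=O)[C@@]1(C)O
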